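**Plan**
- Cuts: the CH2–C2 bond joining the chroman-6-ylmethyl arm to the quaternary butenolide carbon; in the butenolide C2–C3 and the lactone O1–C5; in the chroman C6–CH2, C4–C4a and the aryl O1–C2 ether bond.
- Enabling feature: chroman C4 (the benzylic CH2) is bonded to arene carbon C4a, which is ortho to ring oxygen O1, and C3 bears the hydroxyl. An epoxide spanning C3–C4 and hung from O1 through CMe2 can therefore be opened at C4 by C4a.
- Forward order: phenol → tertiary propargyl ether → alkene → resolved epoxide → pyran ring (step 5) → C6 formyl → benzylic bromide. The butenolide ring is made separately by aldol–lactonisation. The halves are joined by enolate benzylation and all three benzyl ethers fall in one hydrogenolysis.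
- Stereochemistry: chroman C3 (R) is selected by hydrolytic kinetic resolution of the terminal epoxide and survives the cyclisation because its C–O bond is not broken. Butenolide C2 (R) is set by a catalyst-controlled phase-transfer alkylation.

Key step: step 5

Assumption: one of the two pseudoenantiomeric cinchona salts of step 12 is taken to deliver the (2R) centre; a calibration run settles the choice.
Assumption: methyl glyoxylate 15 is used as the freshly distilled monomer.

**Route**

Step 1
Reactants: 1 phenol; 2 2-methylbut-3-yn-2-ol
Product: 4 [(2-methylbut-3-yn-2-yl)oxy]benzene, via 2-methylbut-3-yn-2-yl trifluoroacetate 3 (not isolated)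
Conditions: 2, (CF3CO)2O, DBU, MeCN, −5 °C; then 1, DBU, CuCl2·2H2O (0.1 mol%), MeCN, −5 to 0 °C
Reagents that add atoms: none
Why: Copper-catalysed propargylic substitution, in which the tertiary trifluoroacetate 3 made in the flask from 2 ionises through a copper acetylide and is captured at oxygen by the phenoxide, gives a tertiary aryl propargyl ether that no SN2 reaction can give.

Step 2
Reactants: 4 [(2-methylbut-3-yn-2-yl)oxy]benzene
Product: 5 [(2-methylbut-3-en-2-yl)oxy]benzene
Conditions: H2 (1 atm), Pd/CaCO3 poisoned with Pb(OAc)2 (Lindlar catalyst), quinoline, EtOAc, rt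
Reagents that add atoms: none
Why: Lindlar semihydrogenation of the terminal alkyne should stop at the alkene on the lead-poisoned palladium surface, and room temperature keeps the aryl 1,1-dimethylallyl ether clear of aromatic Claisen rearrangement.

Step 3
Reactants: 5 [(2-methylbut-3-en-2-yl)oxy]benzene
Product: 6 rac-2-(2-phenoxypropan-2-yl)oxirane
Conditions: mCPBA (2 equiv), NaHCO3, CH2Cl2, rt
Reagents that add atoms: mCPBA, O=C(OO)c1cccc(Cl)c1
Why: Prilezhaev epoxidation of the only alkene should be slow but clean, since the alkoxybenzene ring is inert to the peracid and the bicarbonate buffer protects the acid-labile tertiary allylic ether; the epoxide carbon is formed racemic for the resolution that follows.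

Step 4
Reactants: 6 rac-2-(2-phenoxypropan-2-yl)oxirane
Product: 7 (R)-2-(2-phenoxypropan-2-yl)oxirane
Conditions: (S,S)-N,N'-bis(3,5-di-tert-butylsalicylidene)-1,2-cyclohexanediaminocobalt acetate (2 mol%), H2O (0.55 equiv), THF, 0 °C to rt
Reagents that add atoms: none
Why: In this Jacobsen hydrolytic kinetic resolution the catalyst antipode is chosen to hydrate the (S)-epoxide at its terminal carbon, so the unreacted (R)-epoxide should be recovered in high enantiomeric purity once slightly more than half of 6 is consumed; the future chroman C3 configuration is thus selected by the catalyst.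

Step 5
Reactants: 7 (R)-2-(2-phenoxypropan-2-yl)oxirane
Product: 8 (R)-2,2-dimethylchroman-3-ol
Conditions: Sc(OTf)3 (5 mol%), (CF3)2CHOH, 0.02 M, 0 °C to rt
Reagents that add atoms: none
Why: Sc(OTf)3 in the strongly ionising, weakly nucleophilic solvent binds the epoxide oxygen, arene carbon C4a (ortho to the ether oxygen) attacks the terminal CH2, and the arenium ion then loses a proton; this is an intramolecular Friedel-Crafts epoxy-arene cyclisation, the known route from aryl glycidyl ethers to 3-chromanols. The pyran ring closes in the 6-endo mode with respect to the epoxide, C4–C4a being the only skeletal bond made. No stereocentre is created: C3 keeps its (R) configuration because its C–O bond is never broken and the epoxide oxygen simply becomes the hydroxyl. Attack at the terminal rather than the internal epoxide carbon is required, and it is secured by the neopentyl-like crowding of the internal carbon next to CMe2, by the inductive pull of the β-aryloxy group against charge build-up there and by the strain of the 5-exo alternative, while the gem-dimethyl group (Thorpe-Ingold effect) holds the epoxide over the ortho carbon. Ring closure must also outrun intermolecular para-alkylation and ionisation of the tertiary ether, which high dilution, a catalytic mild Lewis acid and the absence of any electron-withdrawing or ionisable para substituent are meant to ensure; this is why the benzylic carbon is introduced only afterwards.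

Step 6
Reactants: 8 (R)-2,2-dimethylchroman-3-ol
Product: 9 (R)-3-(benzyloxy)-2,2-dimethylchroman
Conditions: NaH, BnBr, Bu4NI (cat.), DMF, 0 °C to rt
Reagents that add atoms: benzyl bromide, BrCc1ccccc1
Why: Williamson etherification of the hindered secondary alkoxide touches only the O–H bond, so C3 is unaffected, and a benzyl ether is chosen because it falls with the two others in the last step.

Step 7
Reactants: 9 (R)-3-(benzyloxy)-2,2-dimethylchroman
Product: 11 (R)-3-(benzyloxy)-2,2-dimethylchroman-6-carbaldehyde, via (3R)-3-(benzyloxy)-6-[chloro(methoxy)methyl]-2,2-dimethylchroman 10 (not isolated)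
Conditions: Cl2CHOMe, SnCl4, CH2Cl2, −20 to 0 °C; then H2O
Reagents that add atoms: dichloromethyl methyl ether, COC(Cl)Cl; water, O
Why: In this Rieche formylation the chloro(methoxy)carbenium ion generated by SnCl4 should substitute the alkoxyarene para to ring oxygen O1 (C6), the ortho site C8 being more crowded and the benzyl ring far less nucleophilic, and water then hydrolyses the α-chloro ether 10 to the aldehyde.

Step 8
Reactants: 11 (R)-3-(benzyloxy)-2,2-dimethylchroman-6-carbaldehyde
Product: 12 (R)-[3-(benzyloxy)-2,2-dimethylchroman-6-yl]methanol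
Conditions: NaBH4, MeOH, 0 °C
Reagents that add atoms: none
Why: Borohydride reduction of an aryl aldehyde to the benzylic alcohol should be clean, as no other reducible group is present.

Step 9
Reactants: 12 (R)-[3-(benzyloxy)-2,2-dimethylchroman-6-yl]methanol
Product: 13 (R)-3-(benzyloxy)-6-(bromomethyl)-2,2-dimethylchroman
Conditions: PBr3, Et2O, 0 °C
Reagents that add atoms: phosphorus tribromide, BrP(Br)Br
Why: Bromination of the primary benzylic alcohol through its phosphite ester (SN2 displacement by bromide) should be fast, and the electron-rich benzylic bromide is carried on at once without chromatography.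

Step 10
Reactants: 14 4-hydroxyphenylpyruvic acid; 15 methyl glyoxylate
Product: 17 methyl 4-hydroxy-3-(4-hydroxyphenyl)-5-oxo-2,5-dihydrofuran-2-carboxylate, via 4-hydroxy-3-(4-hydroxyphenyl)-5-methoxy-2,5-dioxopentanoic acid 16 (not isolated)
Conditions: Et3N, THF, 0 °C to rt; then 2 M aq. HCl, rt
Reagents that add atoms: none
Why: This is the classical aldol–lactonisation route to isotetronic acids: the enol of 14 adds through its benzylic carbon to the aldehyde of 15, and on acidification the new hydroxyl closes onto the keto acid carboxyl to give the lactone, which rests as the aryl-conjugated enol; C2 is formed racemic and is reset in step 12.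

Step 11
Reactants: 17 methyl 4-hydroxy-3-(4-hydroxyphenyl)-5-oxo-2,5-dihydrofuran-2-carboxylate
Product: 18 methyl 4-(benzyloxy)-3-[4-(benzyloxy)phenyl]-5-oxo-2,5-dihydrofuran-2-carboxylate
Conditions: BnOH, PPh3, DIAD, THF, 0 °C to rt
Reagents that add atoms: benzyl alcohol, OCc1ccccc1
Why: Mitsunobu etherification should benzylate both acidic hydroxyls (enol and phenol) under neutral conditions, and is chosen over benzyl bromide and base so that the acidic C2–H is not C-benzylated.

Step 12
Reactants: 18 methyl 4-(benzyloxy)-3-[4-(benzyloxy)phenyl]-5-oxo-2,5-dihydrofuran-2-carboxylate; 13 (R)-3-(benzyloxy)-6-(bromomethyl)-2,2-dimethylchroman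
Product: 19 methyl (2R)-4-(benzyloxy)-2-{[(3R)-3-(benzyloxy)-2,2-dimethylchroman-6-yl]methyl}-3-[4-(benzyloxy)phenyl]-5-oxo-2,5-dihydrofuran-2-carboxylate
Conditions: O-allyl-N-(9-anthracenylmethyl)cinchoninium or -cinchonidinium bromide (10 mol%, whichever is required for the 2R configuration), Cs2CO3 (solid), toluene, −20 °C
Reagents that add atoms: none
Why: Proposed new method: deprotonation of 18 at C2 gives a 2-oxidofuran-type dienolate that is also an ester enolate, and ion pairing with the chiral quaternary ammonium cation in toluene is expected to shield one face so that bromide 13 enters at C2 (γ to the lactone carbonyl, which restores the aryl-conjugated butenolide) and sets the quaternary (R) centre under catalyst control, the remote chroman centre having no influence; the closest known reaction type is the asymmetric phase-transfer benzylation of α-substituted β-keto esters and malonates to quaternary centres.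

Step 13
Reactants: 19 methyl (2R)-4-(benzyloxy)-2-{[(3R)-3-(benzyloxy)-2,2-dimethylchroman-6-yl]methyl}-3-[4-(benzyloxy)phenyl]-5-oxo-2,5-dihydrofuran-2-carboxylate
Product: 20 methyl (2R)-4-hydroxy-2-{[(3R)-3-hydroxy-2,2-dimethylchroman-6-yl]methyl}-3-(4-hydroxyphenyl)-5-oxo-2,5-dihydrofuran-2-carboxylate
Conditions: H2 (1 atm), 10% Pd/C, EtOAc/MeOH, rt
Reagents that add atoms: none
Why: Catalytic hydrogenolysis should cleave the three benzyl ethers (enol, phenol and secondary alkyl), while the tetrasubstituted aryl-conjugated butenolide alkene and both stereocentres are expected to be unaffected.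

**Compound list**
1 | phenol | Oc1ccccc1 | starting material
2 | 2-methylbut-3-yn-2-ol | CC(C)(O)C#C | starting material
3 | 2-methylbut-3-yn-2-yl trifluoroacetate | CC(C)(OC(=O)C(F)(F)F)C#C | intermediate
4 | [(2-methylbut-3-yn-2-yl)oxy]benzene | CC(C)(Oc1ccccc1)C#C | intermediate
5 | [(2-methylbut-3-en-2-yl)oxy]benzene | CC(C)(Oc1ccccc1)C=C | intermediate
6 | rac-2-(2-phenoxypropan-2-yl)oxirane | CC(C)(Oc1ccccc1)C1CO1 | intermediate
7 | (R)-2-(2-phenoxypropan-2-yl)oxirane | CC(C)(Oc1ccccc1)[C@H]1CO1 | intermediate
8 | (R)-2,2-dimethylchroman-3-ol | CC1(C)Oc2ccccc2C[C@H]1O | intermediate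
9 | (R)-3-(benzyloxy)-2,2-dimethylchroman | CC1(C)Oc2ccccc2C[C@H]1OCc1ccccc1 | intermediate
10 | (3R)-3-(benzyloxy)-6-[chloro(methoxy)methyl]-2,2-dimethylchroman | COC(Cl)c1ccc2OC(C)(C)[C@H](OCc3ccccc3)Cc2c1 | intermediate
11 | (R)-3-(benzyloxy)-2,2-dimethylchroman-6-carbaldehyde | O=Cc1ccc2OC(C)(C)[C@H](OCc3ccccc3)Cc2c1 | intermediate
12 | (R)-[3-(benzyloxy)-2,2-dimethylchroman-6-yl]methanol | OCc1ccc2OC(C)(C)[C@H](OCc3ccccc3)Cc2c1 | intermediate
13 | (R)-3-(benzyloxy)-6-(bromomethyl)-2,2-dimethylchroman | BrCc1ccc2OC(C)(C)[C@H](OCc3ccccc3)Cc2c1 | intermediate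
14 | 4-hydroxyphenylpyruvic acid | O=C(O)C(=O)Cc1ccc(O)cc1 | starting material
15 | methyl glyoxylate | COC(=O)C=O | starting material
16 | 4-hydroxy-3-(4-hydroxyphenyl)-5-methoxy-2,5-dioxopentanoic acid | COC(=O)C(O)C(c1ccc(O)cc1)C(=O)C(=O)O | intermediate
17 | methyl 4-hydroxy-3-(4-hydroxyphenyl)-5-oxo-2,5-dihydrofuran-2-carboxylate (racemic) | COC(=O)C1OC(=O)C(O)=C1c1ccc(O)cc1 | intermediate
18 | methyl 4-(benzyloxy)-3-[4-(benzyloxy)phenyl]-5-oxo-2,5-dihydrofuran-2-carboxylate (racemic) | COC(=O)C1OC(=O)C(OCc2ccccc2)=C1c1ccc(OCc2ccccc2)cc1 | intermediate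
19 | methyl (2R)-4-(benzyloxy)-2-{[(3R)-3-(benzyloxy)-2,2-dimethylchroman-6-yl]methyl}-3-[4-(benzyloxy)phenyl]-5-oxo-2,5-dihydrofuran-2-carboxylate | COC(=O)[C@]1(Cc2ccc3c(c2)C[C@@H](OCc2ccccc2)C(C)(C)O3)OC(=O)C(OCc2ccccc2)=C1c1ccc(OCc2ccccc2)cc1 | intermediate
20 | methyl (2R)-4-hydroxy-2-{[(3R)-3-hydroxy-2,2-dimethylchroman-6-yl]methyl}-3-(4-hydroxyphenyl)-5-oxo-2,5-dihydrofuran-2-carboxylate | COC(=O)[C@]1(Cc2ccc3c(c2)C[C@@H](O)C(C)(C)O3)OC(=O)C(O)=C1c1ccc(O)cc1 | target

**Totals**
Total step count: 13.
Longest linear sequence: 11 steps (steps 1–9, 12 and 13, from phenol).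

**Steps most likely to fail**

Step 12 (proposed method). The flat dienolate may be discriminated only weakly by the ammonium cation, or alkylation may leak to the benzyloxy-bearing carbon C4 or to the enolate oxygen. The fallback sets out from 18 and 13 and runs the C-benzylation without a chiral catalyst (Cs2CO3, DMF, 0 °C), an ordinary alkylation of a doubly stabilised ester enolate. It should give 19 together with its C2 epimer methyl (2S)-4-(benzyloxy)-2-{[(3R)-3-(benzyloxy)-2,2-dimethylchroman-6-yl]methyl}-3-[4-(benzyloxy)phenyl]-5-oxo-2,5-dihydrofuran-2-carboxylate F1. Because the chroman centre is fixed the two are diastereomers, to be separated by preparative HPLC (on a chiral stationary phase if silica does not resolve them). The route is rejoined at 19.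

Step 5. The arene, activated only by the tether oxygen, may be outpaced by intermolecular para-alkylation, by hydride shift of the activated epoxide to an aldehyde, or by solvent opening of the epoxide. The fallback sets out from 4. Thermal aromatic Claisen rearrangement and electrocyclisation (N,N-diethylaniline, 190 °C) should give 2,2-dimethyl-2H-chromene F2. Jacobsen–Katsuki epoxidation with (R,R)-N,N'-bis(3,5-di-tert-butylsalicylidene)-1,2-cyclohexanediaminomanganese chloride, NaOCl and 4-phenylpyridine N-oxide in CH2Cl2 at 0 °C should give (3R,4R)-3,4-epoxy-2,2-dimethylchroman F3. LiAlH4 in THF then delivers hydride to the benzylic C4, leaving the C3–O bond intact, and the route is rejoined at 8.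

Step 10. The benzylic carbon may be hydroxyalkylated twice, the keto acid may self-condense, or the methyl ester may be lost during acidic ring closure. The fallback sets out from 14. Esterification (MeOH, Me3SiCl) should give methyl 3-(4-hydroxyphenyl)-2-oxopropanoate F4. DBU in MeCN with 15 then effects the aldol addition to dimethyl 2-hydroxy-3-(4-hydroxyphenyl)-4-oxopentanedioate F5, whose alkoxide closes onto the keto ester in the same flask by acyl transfer instead of acid-driven dehydration. The route is rejoined at 17.

**Further compounds**
F1 | step 12 | methyl (2S)-4-(benzyloxy)-2-{[(3R)-3-(benzyloxy)-2,2-dimethylchroman-6-yl]methyl}-3-[4-(benzyloxy)phenyl]-5-oxo-2,5-dihydrofuran-2-carboxylate | COC(=O)[C@@]1(Cc2ccc3c(c2)C[C@@H](OCc2ccccc2)C(C)(C)O3)OC(=O)C(OCc2ccccc2)=C1c1ccc(OCc2ccccc2)cc1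
F2 | step 5 | 2,2-dimethyl-2H-chromene | CC1(C)C=Cc2ccccc2O1
F3 | step 5 | (3R,4R)-3,4-epoxy-2,2-dimethylchroman | CC1(C)Oc2ccccc2[C@H]2O[C@@H]12
F4 | step 10 | methyl 3-(4-hydroxyphenyl)-2-oxopropanoate | COC(=O)C(=O)Cc1ccc(O)cc1
F5 | step 10 | dimethyl 2-hydroxy-3-(4-hydroxyphenyl)-4-oxopentanedioate | COC(=O)C(O)C(c1ccc(O)cc1)C(=O)C(=O)OC
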